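## The problem

- The target 24 is an achiral 1,2-diarylethane with no stereocentre and no ring fusion, so every difficulty is positional.
- Ring A is a 5-alkylresorcinol dimethyl ether whose prenyl group sits on C4, the carbon flanked by the methoxy-bearing carbons C3 and C5, while C2 and C6 are CH. Electrophilic prenylation of such a ring goes to C2/C6, so the prenyl group must be placed by metalation or by construction.
- The rings are joined by a saturated CH2–CH2 bridge, yet the trisubstituted prenyl olefin must survive. This rules out the usual stilbene hydrogenation once the prenyl group is present.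
- Ring B is a 1,2,3,4-tetrasubstituted benzene with three neighbouring oxygens in three different states: OMe on C2, free OH on C3, OAc on C4.
- The acetate lies next to a free phenol, to which it can shift, and it is lost under base or nucleophiles. It must therefore be introduced late and regiospecifically, and the last step must be neither basic nor nucleophilic.
- After its introduction the prenyl olefin forbids hydrogenolysis, strong protic acid, peracids, halogen electrophiles and quinone oxidants.
- The feature that makes the key step possible is the pattern of ring A itself: C3(O)–C4(prenyl)–C5(O), the bridge on C1, hydrogen on C2 and C6. This is exactly the 2-alkyl-3-alkoxy-5-alkylphenol pattern formed when a 3-substituted cyclobutenone (four ring carbons, one oxygen) and a 1-alkoxyalkyne (two ring carbons, one oxygen) are fused thermally.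

## Retrosynthesis

**24 ⇒ 22 (through 23).** The O–CH2 bond of the methoxymethyl ether on O-3 of ring B is cut. The free phenol next to the acetate has to appear last. Of the groups compatible with the route, only this acetal can be removed without base, nucleophile, hydrogen or protic acid. The precursor differs from the target only by the acetal. The forward step must convert the acetal into silyl ether 23 and hydrolyse it without shifting the acetyl group or touching the prenyl olefin.

**22 ⇒ 20 (through 21).** The acyl–O bond on O-4 is cut and O-4 is traced back to its silyl ether. The neighbouring cut, acetylation of a free catechol, would ask two similar phenols to behave differently. Here O-3 is blocked, so the acetate can neither be misplaced nor migrate. The forward step asks for fluoride cleavage and capture of phenoxide 21 by an anhydride in the same flask.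

**20 ⇒ 19.** One O–CH3 bond of ring A is cut. Ring A of 24 is symmetric, but its two methoxy groups need not have the same origin. Allowing one of them to be a phenol opens an unsymmetrical ring synthesis. The forward step is a Williamson methylation of a phenol beside the prenyl group.

**19 ⇒ 14 + 4 (key disconnection).** Two ring bonds of ring A are cut: C(OH)–C(prenyl) and C(OMe)–C(H). The two-carbon unit C(prenyl)–C(OMe) is the ynol ether 4. The remaining four ring carbons and their oxygen fold back to cyclobutenone 14, so that 4 is formally inserted between the carbonyl carbon and C2 of 14.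
- Against the neighbouring cuts: cutting the bridge or the aryl–prenyl bond leaves ring A to be bought and then forced to accept a substituent at its most hindered carbon. Here that carbon is born substituted and the bridge is saturated from the start.
- Simplification: 14 contains neither ring A nor the prenyl group, and 4 is an eight-carbon alkyne.
- The forward reaction must be a neutral thermal cascade with complete regiocontrol.

**14 ⇒ 13 ⇒ 12.** The C1–C2 and C3–C4 bonds of the four-membered ring are cut, and two C–Cl bonds are added. A terminal alkyne is the simplest precursor of a 3-monosubstituted cyclobutenone. The forward steps are a regioselective [2+2] cycloaddition of a dihaloketene and a zinc dechlorination, both of which the ring B ethers must tolerate.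

**12 ⇒ 11 ⇒ 9 ⇒ 8.** The bond between the two future bridge carbons (benzylic CH2–propargylic CH2) is cut. This makes the bridge at the alkane level, so no olefin ever has to be reduced. The forward steps are a hydride reduction, activation of the benzylic alcohol 9 through mesylate 10, and a γ-selective coupling of chloride 11 with an allenylmetal.

**8 ⇒ 7 ⇒ 6 ⇒ 5.** Three O–X bonds are cut. The aldehyde of 5 ranks its three phenols: O-4 is para and the most acidic, O-2 is chelated and the least reactive. Silyl group, acetal and methyl group can therefore be put on in this order without a blocking step. 5 is commercial.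

**4 ⇒ 3 + 2, 3 ⇒ 1.** The propargylic C–C bond is cut. The metalated ynol ether 3 arises from the chloroacetal 1 by double elimination and is alkylated by prenyl bromide 2. The methoxy group of 4 becomes one of the two methoxy groups of ring A.

## Roads not taken

**Alternative 1:** the bridge is cut between its two carbons at the stilbene level, which is the obvious route.
- Forward key step: the ylide of phosphonium salt A1 (from a commercial resorcinol-derived benzyl alcohol by directed lithiation–prenylation, bromination and quaternization) would be condensed with aldehyde 8 in a Wittig reaction to stilbene A2. The disubstituted olefin would then be reduced with diimide to 20.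
- Why the chosen plan is better: A1 costs as many steps as the whole cyclobutenone branch and already needs the metalation that places the prenyl group. The reduction must distinguish a styrenic from a trisubstituted olefin, which catalytic hydrogenation cannot do. No structural problem is solved by the C=C formation.

**Alternative 2:** the aryl–CH2 bond of ring A is cut (sp2–sp3 cross-coupling).
- Forward key step: styrene A3 (from 8 by methylenation) would be hydroborated and coupled with aryl bromide A4 in a B-alkyl Suzuki–Miyaura reaction under PdCl2(dppf) catalysis to give 20.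
- Why the chosen plan is better: the difficulty is hidden in A4. Bromine and prenyl group must be set para to each other on a dimethoxybenzene, with the prenyl group between the methoxy groups, and metalation of such a bromoarene competes with halogen–metal exchange. Two building-block sequences and a palladium step are needed, and ring A is still bought, not built.

**Alternative 3:** ring A is built as a polyketide would be, through a cyclohexane-1,3-dione (biomimetic).
- Forward key step: enone A5 would undergo Michael addition and Claisen cyclization with a malonate, decarboxylation and C-prenylation on the carbon between the two carbonyl groups to give dione A6. A6 would then be aromatized oxidatively and O-methylated to 20.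
- Why the chosen plan is better: A5 needs a four-step homologation of 8. The aromatization of A6 needs a halogen, a quinone or a dehydrogenation catalyst, all of which attack the prenyl olefin or make the enol oxygen add to it. The chosen cascade reaches the aromatic oxidation level by pericyclic steps alone, without any oxidant.

Key step: step 10

Remark: 24 has no stereocentre and no stereogenic double bond; the only chiral species on the route, 16, is a transient racemate. ArB stands for 2-methoxy-3-(methoxymethoxy)-4-[(triisopropylsilyl)oxy]phenyl.

## Route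

Step 1
Reactants: 1 2-chloro-1,1-dimethoxyethane; 2 1-bromo-3-methylbut-2-ene (prenyl bromide)
Product: 4 1-methoxy-5-methylhex-4-en-1-yne, via lithium methoxyacetylide 3 (not isolated)
Conditions: LiN(i-Pr)2 (3.1 equiv), THF, −78 → 0 °C; then 2, DMPU, −78 °C → rt
Reagents that add atoms: none
Why: Two base-induced eliminations (methanol, then HCl) and deprotonation turn the chloroacetal into the metalated ynol ether 3, which is C-alkylated by the allylic bromide at its primary carbon (SN2); this is the standard chloroacetal route to 1-alkoxy-1-alkynes, and a methyl ynol ether cannot lose an alkene by retro-ene reaction on later heating.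

Step 2
Reactants: 5 2,3,4-trihydroxybenzaldehyde
Product: 6 2,3-dihydroxy-4-[(triisopropylsilyl)oxy]benzaldehyde
Conditions: i-Pr3SiCl (1.05 equiv), imidazole, DMF, 0 °C
Reagents that add atoms: triisopropylsilyl chloride, CC(C)[Si](Cl)(C(C)C)C(C)C
Why: Regioselective O-silylation: the 4-OH is para to the formyl group and the most acidic, the 2-OH is tied up in a hydrogen bond to C=O, and the 3-OH is flanked on both sides, so the bulky silyl chloride should go to O-4.

Step 3
Reactants: 6 2,3-dihydroxy-4-[(triisopropylsilyl)oxy]benzaldehyde
Product: 7 2-hydroxy-3-(methoxymethoxy)-4-[(triisopropylsilyl)oxy]benzaldehyde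
Conditions: MeOCH2Cl (1.2 equiv), i-Pr2NEt, CH2Cl2, 0 °C
Reagents that add atoms: chloromethyl methyl ether, COCCl
Why: O-alkylation with a reactive chloromethyl ether under amine base leaves the chelated 2-OH untouched, as in the known 3,4-bis-protection of this aldehyde; the mild base at 0 °C keeps the phenoxide concentration low, so the hindered silyl group should not shift from O-4 to O-3.

Step 4
Reactants: 7 2-hydroxy-3-(methoxymethoxy)-4-[(triisopropylsilyl)oxy]benzaldehyde
Product: 8 2-methoxy-3-(methoxymethoxy)-4-[(triisopropylsilyl)oxy]benzaldehyde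
Conditions: MeI, K2CO3, acetone, 50 °C
Reagents that add atoms: iodomethane, CI
Why: Williamson methylation of the remaining chelated phenol; no free hydroxyl is left next to the silyl ether, and anhydrous carbonate in acetone does not cleave an aryl triisopropylsilyl ether.

Step 5
Reactants: 8 2-methoxy-3-(methoxymethoxy)-4-[(triisopropylsilyl)oxy]benzaldehyde
Product: 9 {2-methoxy-3-(methoxymethoxy)-4-[(triisopropylsilyl)oxy]phenyl}methanol
Conditions: NaBH4, THF/MeOH, 0 °C
Reagents that add atoms: none
Why: Hydride reduction of an aryl aldehyde; silyl ether and acetal are inert to borohydride at 0 °C.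

Step 6
Reactants: 9 {2-methoxy-3-(methoxymethoxy)-4-[(triisopropylsilyl)oxy]phenyl}methanol
Product: 11 [4-(chloromethyl)-3-methoxy-2-(methoxymethoxy)phenoxy]triisopropylsilane, via benzylic mesylate 10 (not isolated)
Conditions: MsCl, Et3N, CH2Cl2, 0 °C → rt
Reagents that add atoms: methanesulfonyl chloride, CS(=O)(=O)Cl
Why: Mesylation of the electron-rich benzylic alcohol is followed in the same flask by displacement with the chloride set free; the conditions stay basic, so the acetal survives, and the chloride is more stable than the corresponding bromide.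

Step 7
Reactants: 11 [4-(chloromethyl)-3-methoxy-2-(methoxymethoxy)phenoxy]triisopropylsilane
Product: 12 [4-(but-3-yn-1-yl)-3-methoxy-2-(methoxymethoxy)phenoxy]triisopropylsilane
Conditions: allenylmagnesium bromide (from HC≡CCH2Br, Mg, HgCl2 1 mol%, Et2O, 0 °C); then 11, Et2O, 0 °C → rt
Reagents that add atoms: propargyl bromide (3-bromoprop-1-yne), C#CCBr
Why: Uncatalysed coupling of an allenyl Grignard reagent with a benzylic halide occurs through the γ-carbon (SE2′) and gives the homopropargyl arene, the standard entry to 4-aryl-1-butynes; it creates the saturated two-carbon bridge of the target.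

Step 8
Reactants: 12 [4-(but-3-yn-1-yl)-3-methoxy-2-(methoxymethoxy)phenoxy]triisopropylsilane
Product: 13 4,4-dichloro-3-(2-ArB-ethyl)cyclobut-2-en-1-one
Conditions: Cl3CCOCl, Zn–Cu couple, Et2O/DME, rt
Reagents that add atoms: trichloroacetyl chloride, ClC(=O)C(Cl)(Cl)Cl
Why: [2+2] cycloaddition of dichloroketene, generated by zinc dehalogenation of the acid chloride, to a terminal alkyne; the ketene carbonyl carbon bonds to the terminal alkyne carbon, so the chain ends on C3 and the chlorines on C4, and DME ties up ZnCl2 and thus spares the acetal.

Step 9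
Reactants: 13 4,4-dichloro-3-(2-ArB-ethyl)cyclobut-2-en-1-one
Product: 14 3-(2-ArB-ethyl)cyclobut-2-en-1-one
Conditions: Zn dust, AcOH, TMEDA, EtOH, 0 °C → rt
Reagents that add atoms: none
Why: Reductive removal of both α-chlorines by zinc in buffered acetic acid, the standard second half of the two-step alkyne-to-cyclobutenone sequence; the amine buffer prevents over-reduction and double bond migration.

Step 10
Reactants: 14 3-(2-ArB-ethyl)cyclobut-2-en-1-one; 4 1-methoxy-5-methylhex-4-en-1-yne
Product: 19 3-methoxy-2-(3-methylbut-2-en-1-yl)-5-(2-ArB-ethyl)phenol, via vinylketene 15 (not isolated), via alkenylcyclobutenone 16 (not isolated), via dienylketene 17 (not isolated), via cyclohexadienone 18 (not isolated)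
Conditions: 4 (1.5 equiv), toluene, 80 °C then 110 °C
Reagents that add atoms: none
Why: This is a Danheiser benzannulation. At 80 °C cyclobutenone 14 opens by a reversible 4π electrocyclic reaction to vinylketene 15, which the electron-rich ynol ether 4 captures in a [2+2] cycloaddition to give alkenylcyclobutenone 16. A second 4π opening gives dienylketene 17, whose 6π electrocyclization joins the ketene carbon to the terminal methylene carbon and closes the six-membered ring A as cyclohexadienone 18, which tautomerizes to phenol 19. The closest known reaction type is the thermal union of 3-alkylcyclobutenones with 1-alkoxyalkynes to give 2,5-dialkyl-3-alkoxyphenols. Ring A is thus closed by a disrotatory 6π electrocyclization; only the isomer of 17 with ketene and vinyl group on the same side of the central double bond can close, and the other isomer returns to 16, so the whole sequence drains through 17. No stereocentre is formed in 19, and the one in 16 is transient. The step needs regiocontrol in the [2+2] event and chemoselectivity for the ynol ether: the methoxy lone pair makes the prenyl-bearing alkyne carbon the nucleophile that attacks the ketene carbonyl carbon, which places the prenyl group between the two oxygens, and the ynol ether outcompetes the prenyl olefin and the arenes as ketenophile. An excess of 4 keeps 15 from dimerizing or acylating 19.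

Step 11
Reactants: 19 3-methoxy-2-(3-methylbut-2-en-1-yl)-5-(2-ArB-ethyl)phenol
Product: 20 [4-{2-[3,5-dimethoxy-4-(3-methylbut-2-en-1-yl)phenyl]ethyl}-3-methoxy-2-(methoxymethoxy)phenoxy]triisopropylsilane
Conditions: MeI, K2CO3, acetone, reflux
Reagents that add atoms: iodomethane, CI
Why: Williamson methylation of the only free phenol makes ring A symmetric; silyl ether, acetal and prenyl olefin are inert to carbonate in acetone.

Step 12
Reactants: 20 [4-{2-[3,5-dimethoxy-4-(3-methylbut-2-en-1-yl)phenyl]ethyl}-3-methoxy-2-(methoxymethoxy)phenoxy]triisopropylsilane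
Product: 22 4-{2-[3,5-dimethoxy-4-(3-methylbut-2-en-1-yl)phenyl]ethyl}-3-methoxy-2-(methoxymethoxy)phenyl acetate, via tetrabutylammonium phenoxide 21 (not isolated)
Conditions: Bu4NF (1.1 equiv), THF, 0 °C; then Ac2O, 0 °C → rt
Reagents that add atoms: acetic anhydride, CC(=O)OC(C)=O
Why: Fluoride cleaves the aryl silyl ether and the phenoxide is acylated in the same flask; O-3 is still blocked as the acetal, so the acetate is fixed on O-4 and cannot migrate.

Step 13
Reactants: 22 4-{2-[3,5-dimethoxy-4-(3-methylbut-2-en-1-yl)phenyl]ethyl}-3-methoxy-2-(methoxymethoxy)phenyl acetate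
Product: 24 4-{2-[3,5-dimethoxy-4-(3-methylbut-2-en-1-yl)phenyl]ethyl}-2-hydroxy-3-methoxyphenyl acetate, via trimethylsilyl ether 23 (not isolated)
Conditions: Me3SiOTf, 2,2′-bipyridyl, CH2Cl2, 0 °C; then H2O
Reagents that add atoms: none
Why: Non-protic cleavage of an aryl methoxymethyl ether: the silyl triflate–bipyridyl pair converts the acetal into silyl ether 23 and a pyridinium salt, and water then frees the phenol; the medium stays buffered and free of nucleophiles and hydrogen, so the aryl acetate should stay on O-4 and the prenyl olefin should be untouched.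

## Compound list

1 | 2-chloro-1,1-dimethoxyethane (chloroacetaldehyde dimethyl acetal) | ClCC(OC)OC | starting material
2 | 1-bromo-3-methylbut-2-ene (prenyl bromide) | BrCC=C(C)C | starting material
3 | lithium methoxyacetylide | [Li]C#COC | intermediate (not isolated)
4 | 1-methoxy-5-methylhex-4-en-1-yne | COC#CCC=C(C)C | intermediate
5 | 2,3,4-trihydroxybenzaldehyde | O=Cc1ccc(O)c(O)c1O | starting material
6 | 2,3-dihydroxy-4-[(triisopropylsilyl)oxy]benzaldehyde | O=Cc1ccc(O[Si](C(C)C)(C(C)C)C(C)C)c(O)c1O | intermediate
7 | 2-hydroxy-3-(methoxymethoxy)-4-[(triisopropylsilyl)oxy]benzaldehyde | O=Cc1ccc(O[Si](C(C)C)(C(C)C)C(C)C)c(OCOC)c1O | intermediate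
8 | 2-methoxy-3-(methoxymethoxy)-4-[(triisopropylsilyl)oxy]benzaldehyde | O=Cc1ccc(O[Si](C(C)C)(C(C)C)C(C)C)c(OCOC)c1OC | intermediate
9 | {2-methoxy-3-(methoxymethoxy)-4-[(triisopropylsilyl)oxy]phenyl}methanol | OCc1ccc(O[Si](C(C)C)(C(C)C)C(C)C)c(OCOC)c1OC | intermediate
10 | {2-methoxy-3-(methoxymethoxy)-4-[(triisopropylsilyl)oxy]phenyl}methyl methanesulfonate | CS(=O)(=O)OCc1ccc(O[Si](C(C)C)(C(C)C)C(C)C)c(OCOC)c1OC | intermediate (not isolated)
11 | [4-(chloromethyl)-3-methoxy-2-(methoxymethoxy)phenoxy]triisopropylsilane | ClCc1ccc(O[Si](C(C)C)(C(C)C)C(C)C)c(OCOC)c1OC | intermediate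
12 | [4-(but-3-yn-1-yl)-3-methoxy-2-(methoxymethoxy)phenoxy]triisopropylsilane | C#CCCc1ccc(O[Si](C(C)C)(C(C)C)C(C)C)c(OCOC)c1OC | intermediate
13 | 4,4-dichloro-3-(2-{2-methoxy-3-(methoxymethoxy)-4-[(triisopropylsilyl)oxy]phenyl}ethyl)cyclobut-2-en-1-one | O=C1C=C(CCc2ccc(O[Si](C(C)C)(C(C)C)C(C)C)c(OCOC)c2OC)C1(Cl)Cl | intermediate
14 | 3-(2-{2-methoxy-3-(methoxymethoxy)-4-[(triisopropylsilyl)oxy]phenyl}ethyl)cyclobut-2-en-1-one | O=C1C=C(CCc2ccc(O[Si](C(C)C)(C(C)C)C(C)C)c(OCOC)c2OC)C1 | intermediate
15 | 3-(2-ArB-ethyl)buta-1,3-dien-1-one (vinylketene) | O=C=CC(=C)CCc1ccc(O[Si](C(C)C)(C(C)C)C(C)C)c(OCOC)c1OC | intermediate (not isolated)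
16 | 3-methoxy-2-(3-methylbut-2-en-1-yl)-4-(4-ArB-but-1-en-2-yl)cyclobut-2-en-1-one (racemic) | O=C1C(CC=C(C)C)=C(OC)C1C(=C)CCc2ccc(O[Si](C(C)C)(C(C)C)C(C)C)c(OCOC)c2OC | intermediate (not isolated)
17 | 3-methoxy-2-(3-methylbut-2-en-1-yl)-5-methylidene-7-ArB-hepta-1,3-dien-1-one (ketene and vinyl group cis) | O=C=C(CC=C(C)C)/C(OC)=C\C(=C)CCc1ccc(O[Si](C(C)C)(C(C)C)C(C)C)c(OCOC)c1OC | intermediate (not isolated)
18 | 3-methoxy-2-(3-methylbut-2-en-1-yl)-5-(2-ArB-ethyl)cyclohexa-2,4-dien-1-one | O=C1CC(CCc2ccc(O[Si](C(C)C)(C(C)C)C(C)C)c(OCOC)c2OC)=CC(OC)=C1CC=C(C)C | intermediate (not isolated)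
19 | 3-methoxy-5-(2-{2-methoxy-3-(methoxymethoxy)-4-[(triisopropylsilyl)oxy]phenyl}ethyl)-2-(3-methylbut-2-en-1-yl)phenol | COc1cc(CCc2ccc(O[Si](C(C)C)(C(C)C)C(C)C)c(OCOC)c2OC)cc(O)c1CC=C(C)C | intermediate
20 | [4-{2-[3,5-dimethoxy-4-(3-methylbut-2-en-1-yl)phenyl]ethyl}-3-methoxy-2-(methoxymethoxy)phenoxy]triisopropylsilane | COc1cc(CCc2ccc(O[Si](C(C)C)(C(C)C)C(C)C)c(OCOC)c2OC)cc(OC)c1CC=C(C)C | intermediate
21 | tetrabutylammonium 4-{2-[3,5-dimethoxy-4-(3-methylbut-2-en-1-yl)phenyl]ethyl}-3-methoxy-2-(methoxymethoxy)phenoxide | CCCC[N+](CCCC)(CCCC)CCCC.COc1cc(CCc2ccc([O-])c(OCOC)c2OC)cc(OC)c1CC=C(C)C | intermediate (not isolated)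
22 | 4-{2-[3,5-dimethoxy-4-(3-methylbut-2-en-1-yl)phenyl]ethyl}-3-methoxy-2-(methoxymethoxy)phenyl acetate | COc1cc(CCc2ccc(OC(C)=O)c(OCOC)c2OC)cc(OC)c1CC=C(C)C | intermediate
23 | 4-{2-[3,5-dimethoxy-4-(3-methylbut-2-en-1-yl)phenyl]ethyl}-3-methoxy-2-[(trimethylsilyl)oxy]phenyl acetate | COc1cc(CCc2ccc(OC(C)=O)c(O[Si](C)(C)C)c2OC)cc(OC)c1CC=C(C)C | intermediate (not isolated)
24 | 4-{2-[3,5-dimethoxy-4-(3-methylbut-2-en-1-yl)phenyl]ethyl}-2-hydroxy-3-methoxyphenyl acetate (CNP0143232.0) | COc1cc(CCc2ccc(OC(C)=O)c(O)c2OC)cc(OC)c1CC=C(C)C | target

## Step count and least certain steps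

Total step count: 13. Longest linear sequence: 12 (steps 2–13, from 5); step 1 is a one-step side branch to 4.

**Step 10 (key step).**
- What may go wrong: the vinylketene may be diverted into dimerization or into acylation of the phenol as it forms, or the ynol ether may polymerize thermally before it is captured, so that conversion stalls. The regiochemistry is not in doubt.
- Fallback: it sets out from aldehyde 8 and returns at 20. Horner–Wadsworth–Emmons olefination of 8 with commercial diethyl (3,5-dimethoxybenzyl)phosphonate (NaH, THF) should give the des-prenyl (E)-stilbene F1. Hydrogenation (H2, Pd/C, EtOAc), harmless because no prenyl group is present yet, should give the des-prenyl bibenzyl F2. Lithiation of F2 between the two methoxy groups of ring A (n-BuLi, TMEDA, THF, 0 °C), transmetalation with CuBr·SMe2 and alkylation with 2 should give 20.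

**Step 8.**
- What may go wrong: zinc chloride and the acid chloride may cleave the acetal or acylate the electron-rich ring B, and the ketene may oligomerize faster than it adds.
- Fallback: it sets out from alkyne 12 and returns at 14, bypassing 13 and step 9. A keteniminium salt made from N,N-dimethylacetamide, Tf2O and 2,4,6-collidine should add to 12 in a [2+2] cycloaddition to give the cyclobuteniminium triflate F3. Hydrolysis with aqueous NaHCO3 should give 14.

**Step 7.**
- What may go wrong: attack through the α-carbon of the Grignard reagent would give the allenic isomer, and reductive homocoupling of the benzylic chloride would waste material.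
- Fallback: it sets out from 11 and returns at 12. Lithiated 1-(trimethylsilyl)propyne (n-BuLi, THF, −78 °C) is alkylated by 11 only at its CH2 terminus and should give the silylalkyne F4. C-Desilylation with catalytic AgNO3 in aqueous acetone, which leaves the aryl silyl ether alone, should give 12.

**Step 3.**
- What may go wrong: a base-induced shift of the silyl group from O-4 to O-3, or alkylation at O-2, would scramble the oxygen pattern.
- Fallback: it sets out from 5 and returns at 8, with a non-migrating group on O-4 that is exchanged before any olefin or alkyne exists.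
  - Benzylation of 5 at O-4 (BnBr, NaHCO3, MeCN) should give the benzyl ether F5.
  - MeOCH2Cl/i-Pr2NEt should give the acetal F6.
  - MeI/K2CO3 should give the methyl ether F7.
  - Hydrogenolysis (H2, Pd/C, EtOAc) should give the phenol F8.
  - i-Pr3SiCl/imidazole should then give 8.

**Step 13.**
- What may go wrong: loss of the acetyl group or its shift to the neighbouring oxygen as the phenol is set free, or addition of acid to the prenyl olefin.
- Fallback: it sets out from 22 and returns at 24. HCl in methanol (conditions used routinely on prenylated phenols) should remove acetal and acetyl group together and give the catechol F9. Acetylation with one equivalent of Ac2O and 2,4,6-collidine at low temperature should then go to the less hindered O-4, since O-3 is flanked by the methoxy group and O-4, and give 24.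

## Further compounds

F1 | step 10 | {4-[(E)-2-(3,5-dimethoxyphenyl)ethenyl]-3-methoxy-2-(methoxymethoxy)phenoxy}triisopropylsilane | COc1cc(/C=C/c2ccc(O[Si](C(C)C)(C(C)C)C(C)C)c(OCOC)c2OC)cc(OC)c1
F2 | step 10 | {4-[2-(3,5-dimethoxyphenyl)ethyl]-3-methoxy-2-(methoxymethoxy)phenoxy}triisopropylsilane | COc1cc(CCc2ccc(O[Si](C(C)C)(C(C)C)C(C)C)c(OCOC)c2OC)cc(OC)c1
F3 | step 8 | N-[3-(2-ArB-ethyl)cyclobut-2-en-1-ylidene]-N-methylmethanaminium trifluoromethanesulfonate | C[N+](C)=C1C=C(CCc2ccc(O[Si](C(C)C)(C(C)C)C(C)C)c(OCOC)c2OC)C1.[O-]S(=O)(=O)C(F)(F)F
F4 | step 7 | {3-methoxy-2-(methoxymethoxy)-4-[4-(trimethylsilyl)but-3-yn-1-yl]phenoxy}triisopropylsilane | C[Si](C)(C)C#CCCc1ccc(O[Si](C(C)C)(C(C)C)C(C)C)c(OCOC)c1OC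
F5 | step 3 | 4-(benzyloxy)-2,3-dihydroxybenzaldehyde | O=Cc1ccc(OCc2ccccc2)c(O)c1O
F6 | step 3 | 4-(benzyloxy)-2-hydroxy-3-(methoxymethoxy)benzaldehyde | O=Cc1ccc(OCc2ccccc2)c(OCOC)c1O
F7 | step 3 | 4-(benzyloxy)-2-methoxy-3-(methoxymethoxy)benzaldehyde | O=Cc1ccc(OCc2ccccc2)c(OCOC)c1OC
F8 | step 3 | 4-hydroxy-2-methoxy-3-(methoxymethoxy)benzaldehyde | O=Cc1ccc(O)c(OCOC)c1OC
F9 | step 13 | 4-{2-[3,5-dimethoxy-4-(3-methylbut-2-en-1-yl)phenyl]ethyl}-3-methoxybenzene-1,2-diol | COc1cc(CCc2ccc(O)c(O)c2OC)cc(OC)c1CC=C(C)C
A1 | alternative 1 | {[3,5-dimethoxy-4-(3-methylbut-2-en-1-yl)phenyl]methyl}triphenylphosphonium bromide | COc1cc(C[P+](c2ccccc2)(c2ccccc2)c2ccccc2)cc(OC)c1CC=C(C)C.[Br-]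
A2 | alternative 1 | [4-{2-[3,5-dimethoxy-4-(3-methylbut-2-en-1-yl)phenyl]ethenyl}-3-methoxy-2-(methoxymethoxy)phenoxy]triisopropylsilane (E/Z mixture) | COc1cc(C=Cc2ccc(O[Si](C(C)C)(C(C)C)C(C)C)c(OCOC)c2OC)cc(OC)c1CC=C(C)C
A3 | alternative 2 | [4-ethenyl-3-methoxy-2-(methoxymethoxy)phenoxy]triisopropylsilane | C=Cc1ccc(O[Si](C(C)C)(C(C)C)C(C)C)c(OCOC)c1OC
A4 | alternative 2 | 5-bromo-1,3-dimethoxy-2-(3-methylbut-2-en-1-yl)benzene | COc1cc(Br)cc(OC)c1CC=C(C)C
A5 | alternative 3 | (E)-6-{2-methoxy-3-(methoxymethoxy)-4-[(triisopropylsilyl)oxy]phenyl}hex-3-en-2-one | CC(=O)/C=C/CCc1ccc(O[Si](C(C)C)(C(C)C)C(C)C)c(OCOC)c1OC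
A6 | alternative 3 | 5-(2-{2-methoxy-3-(methoxymethoxy)-4-[(triisopropylsilyl)oxy]phenyl}ethyl)-2-(3-methylbut-2-en-1-yl)cyclohexane-1,3-dione | O=C1CC(CCc2ccc(O[Si](C(C)C)(C(C)C)C(C)C)c(OCOC)c2OC)CC(=O)C1CC=C(C)C
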